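The route rests on cutting the seven-membered carbocycle at its two aryl–C(sp3) bonds that lie meta to the phenolic oxygens and are therefore closed to Friedel–Crafts chemistry: CH2 to C-4 of the central benzodifuran ring, and C-1 of the fused resorcinol ring to C-5 of the second dihydrofuran. One palladium-catalysed operation should forge both from an enantiopure bromo-benzodifuran, still a 2-arylbenzofuran on one side, and a chloroaryl methyl ketone: ketone α-arylation, then dearomative reductive Heck closure. This formal (4+3) annulation exploits the peri relationship of C-4 and C-5 and sets the trans C-5/C-6 stereocentres. Aryl addition, ionic hydrogenation and demethylation complete the synthesis.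

Key step: step 9

Remark on locants: the central tricycle is numbered as benzo[1,2-b:5,4-b']difuran (O-1, C-2, C-3, C-4, C-5, C-6, O-7, C-8); "ring C" is the resorcinol ring inside the seven-membered ring.
Assumption: Rh2(R-PTAD)4 (dirhodium tetrakis[(R)-(1-adamantyl)(N-phthalimido)acetate]) is taken to deliver the (3R)-configured insertion product; if the sense of induction is the opposite, the (S)-configured catalyst is used.
Assumption: all eight phenols are carried as methyl ethers; the two 4-methoxybenzyl ethers of 7 are not protecting groups but supply C-2 and C-6 with their aryl substituents.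

Step 1
Reactants: 1 1-bromo-3,5-dimethoxybenzene; 2 3,5-dimethoxybenzoyl chloride
Product: 3 (2-bromo-4,6-dimethoxyphenyl)(3,5-dimethoxyphenyl)methanone
Conditions: AlCl3 (1.1 equiv), CH2Cl2, 0 °C
Reagents that add atoms: none
Why: Friedel–Crafts acylation should enter ortho to bromine and para to a methoxy group (the site between the two methoxy groups is the more hindered one), and one equivalent of Lewis acid at 0 °C should avoid ortho-demethylation.

Step 2
Reactants: 3 (2-bromo-4,6-dimethoxyphenyl)(3,5-dimethoxyphenyl)methanone
Product: 4 2-bromo-3-(3,5-dimethoxybenzoyl)-4,6-dimethoxybenzaldehyde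
Conditions: Cl2CHOMe, TiCl4, CH2Cl2, −10 °C to rt; aqueous work-up
Reagents that add atoms: dichloromethyl methyl ether, COC(Cl)Cl; water, O
Why: Rieche formylation should take the remaining position ortho to bromine, which is para and ortho to the two methoxy groups and meta to the ketone, while the benzoyl ring is deactivated at all its methoxy-activated positions by the conjugated, titanium-bound carbonyl.

Step 3
Reactants: 4 2-bromo-3-(3,5-dimethoxybenzoyl)-4,6-dimethoxybenzaldehyde
Product: 5 2-bromo-3-(3,5-dimethoxybenzoyl)-4,6-dihydroxybenzaldehyde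
Conditions: BCl3 (excess), CH2Cl2, −78 °C to rt; aqueous work-up
Reagents that add atoms: none
Why: Chelation-controlled BCl3 demethylation should cleave only the two methoxy groups ortho to a carbonyl (one next to the aldehyde, one next to the ketone) and leave the meta-disposed methoxy groups of the benzoyl ring.

Step 4
Reactants: 5 2-bromo-3-(3,5-dimethoxybenzoyl)-4,6-dihydroxybenzaldehyde; 6 4-methoxybenzyl chloride (two equivalents are consumed, one per phenol)
Product: 7 2-bromo-3-(3,5-dimethoxybenzoyl)-4,6-bis[(4-methoxybenzyl)oxy]benzaldehyde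
Conditions: 6 (2.4 equiv), K2CO3 (3 equiv), NaI (cat.), DMF, 60 °C
Reagents that add atoms: 4-methoxybenzyl chloride (the second equivalent of 6), COc1ccc(CCl)cc1
Why: Double Williamson etherification should alkylate both chelated phenols, one equivalent of the benzyl chloride on each, under these forcing but mild conditions, and each benzylic CH2 later becomes a furan carbon carrying its 4-methoxyphenyl group.

Step 5
Reactants: 7 2-bromo-3-(3,5-dimethoxybenzoyl)-4,6-bis[(4-methoxybenzyl)oxy]benzaldehyde
Product: 8 [4-bromo-6-[(4-methoxybenzyl)oxy]-2-(4-methoxyphenyl)-1-benzofuran-5-yl](3,5-dimethoxyphenyl)methanone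
Conditions: phosphazene base P4-t-Bu (1.1 equiv), toluene, 80 °C
Reagents that add atoms: none
Why: Phosphazene-base-mediated intramolecular aldol-type condensation of an o-(arylmethoxy)benzaldehyde (benzofuran synthesis) should occur only on the aldehyde side, because the benzylic carbanion adds fast and irreversibly (after dehydration) to the formyl group, whereas addition of the other ether carbanion to the hindered, doubly ortho-substituted diaryl ketone is slow and reversible with one equivalent of base.

Step 6
Reactants: 8 [4-bromo-6-[(4-methoxybenzyl)oxy]-2-(4-methoxyphenyl)-1-benzofuran-5-yl](3,5-dimethoxyphenyl)methanone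
Product: 9 hydrazone of ketone 8
Conditions: N2H4·H2O (10 equiv), AcOH (cat.), n-BuOH, 110 °C
Reagents that add atoms: hydrazine, NN
Why: Condensation of hydrazine with the diaryl ketone (hydrazone formation) should be forced by excess reagent and heat although the carbonyl is flanked by two ortho substituents; the hydrazone geometry is irrelevant.

Step 7
Reactants: 9 hydrazone of ketone 8
Product: 12 (2R,3R)-4-bromo-3-(3,5-dimethoxyphenyl)-2,6-bis(4-methoxyphenyl)-2,3-dihydrobenzo[1,2-b:5,4-b']difuran, via diazo compound 10 (not isolated), via cis-dihydrobenzodifuran 11 (not isolated)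
Conditions: MnO2, CH2Cl2, 0 °C, filtration; Rh2(R-PTAD)4 (1 mol %), CH2Cl2, 0 °C to rt; then BF3·OEt2, 0 °C to rt
Reagents that add atoms: none
Why: Oxidation should give a donor/donor diazo compound whose chiral dirhodium carbene undergoes 1,5 C–H insertion into the benzylic ether CH2 to give the cis-2,3-diaryl dihydrofuran with C-3 set by the catalyst, after which the Lewis acid should epimerise only C-2 by reversible ionisation of the benzylic C–O bond (4-methoxybenzyl cation) to the favoured trans isomer with C-3 untouched.

Step 8
Reactants: 13 1-chloro-3,5-dimethoxybenzene; 14 acetyl chloride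
Product: 15 1-(2-chloro-4,6-dimethoxyphenyl)ethanone
Conditions: AlCl3 (1.1 equiv), CH2Cl2, 0 °C
Reagents that add atoms: none
Why: Friedel–Crafts acetylation should enter ortho to chlorine and para to a methoxy group, by the same preference as in step 1.

Step 9
Reactants: 12 (2R,3R)-4-bromo-3-(3,5-dimethoxyphenyl)-2,6-bis(4-methoxyphenyl)-2,3-dihydrobenzo[1,2-b:5,4-b']difuran; 15 1-(2-chloro-4,6-dimethoxyphenyl)ethanone
Product: 17 (2R,3R,5R,6R)-hexamethoxy seven-membered-ring ketone, via open-chain chloroaryl ketone 16 (not isolated)
Conditions: 15 (1.3 equiv, added slowly), Pd(OAc)2 (5 mol %), XPhos (10 mol %), K3PO4 (3 equiv), toluene, 80 °C; then HCO2Na (5 equiv), DMF, 110 °C, same pot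
Reagents that add atoms: none
Why: Proposed new method: zerovalent palladium should insert first into the hindered C-4–Br bond of 12 (before the C–Cl bond of 15) and the ketone enolate is C-arylated (Buchwald–Hartwig-type ketone α-arylation, forming the CH2–C-4 bond) to give 16; at the higher temperature the same catalyst inserts into the aryl–Cl bond, the arylpalladium adds across the furan C-5=C-6 bond (7-exo-trig syn-carbopalladation, forming the ring C–C-5 bond and closing the seven-membered ring), and the tertiary benzylic alkylpalladium at C-6, which has no syn β-hydrogen, is reduced by formate with retention. The closest known reactions are the palladium-catalysed α-arylation of aryl methyl ketones and the intramolecular dearomative reductive Heck reaction of indoles and benzofurans, here combined in one pot as a formal (4+3) annulation on a 2-arylbenzofuran that carries hydrogen at the arylated carbon. The C-5 stereocentre should be set by the C-3 aryl group of 12, which shields one face of the region around C-4 so that the CH2–C(=O) tether and the incoming ring C pass over the opposite face. The C-6 stereocentre follows from syn addition and stereoretentive hydride delivery, which places the two aryl groups trans. The step needs chemoselectivity (Br before Cl, secured by the halide difference and the two temperatures), regioselectivity (7-exo at C-5 instead of 8-endo at C-6, secured by the tether length) and suppression of rearomatising C–H arylation (secured by excess formate, which should reduce the alkylpalladium before base removes the anti hydrogen at C-5). Double arylation of the ketone is blocked by the two ortho substituents flanking C-4.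

Step 10
Reactants: 17 (2R,3R,5R,6R)-hexamethoxy seven-membered-ring ketone; 18 (2,4-dimethoxyphenyl)magnesium bromide
Product: 19 tertiary carbinol (2,4-dimethoxyphenyl adduct of 17)
Conditions: 18 (3 equiv), LaCl3·2LiCl (1 equiv), THF, 0 °C; aqueous work-up
Reagents that add atoms: none
Why: Lanthanum-promoted 1,2-addition of the aryl Grignard reagent should outrun enolisation of the benzylic ketone, and the configuration of the new carbinol carbon is irrelevant because it is ionised in the next step.

Step 11
Reactants: 19 tertiary carbinol (2,4-dimethoxyphenyl adduct of 17)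
Product: 20 octa-O-methyl ether of the target
Conditions: Et3SiH (5 equiv), CF3CO2H (3 equiv), CH2Cl2, −40 °C
Reagents that add atoms: none
Why: Ionic hydrogenation (SN1) should ionise the carbinol to a doubly aryl-stabilised cation and deliver hydride to the convex face of the folded seven-membered ring, anti to the central ring and the C-3 aryl group, which leaves the 2,4-dimethoxyphenyl group pseudo-equatorial and sets the R configuration, while the low temperature keeps the benzylic ethers of the dihydrofurans intact.

Step 12
Reactants: 20 octa-O-methyl ether of the target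
Product: 21 CNP0154047.1
Conditions: BBr3 (excess), CH2Cl2, −78 °C to rt; MeOH quench
Reagents that add atoms: none
Why: Lewis acid-mediated cleavage of all eight aryl methyl ethers (BBr3 demethylation) touches no stereocentre, and any reversible opening of a dihydrofuran should reclose to the favoured trans isomer.

Compound list
1 | 1-bromo-3,5-dimethoxybenzene | COc1cc(Br)cc(OC)c1 | starting material
2 | 3,5-dimethoxybenzoyl chloride | COc1cc(cc(OC)c1)C(Cl)=O | starting material
3 | (2-bromo-4,6-dimethoxyphenyl)(3,5-dimethoxyphenyl)methanone | COc1cc(OC)c(C(=O)c2cc(OC)cc(OC)c2)c(Br)c1 | intermediate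
4 | 2-bromo-3-(3,5-dimethoxybenzoyl)-4,6-dimethoxybenzaldehyde | COc1cc(OC)c(C(=O)c2cc(OC)cc(OC)c2)c(Br)c1C=O | intermediate
5 | 2-bromo-3-(3,5-dimethoxybenzoyl)-4,6-dihydroxybenzaldehyde | Oc1cc(O)c(C(=O)c2cc(OC)cc(OC)c2)c(Br)c1C=O | intermediate
6 | 4-methoxybenzyl chloride | COc1ccc(CCl)cc1 | starting material
7 | 2-bromo-3-(3,5-dimethoxybenzoyl)-4,6-bis[(4-methoxybenzyl)oxy]benzaldehyde | O=Cc1c(Br)c(C(=O)c2cc(OC)cc(OC)c2)c(OCc2ccc(OC)cc2)cc1OCc1ccc(OC)cc1 | intermediate
8 | [4-bromo-6-[(4-methoxybenzyl)oxy]-2-(4-methoxyphenyl)-1-benzofuran-5-yl](3,5-dimethoxyphenyl)methanone | COc1ccc(cc1)-c1cc2c(Br)c(C(=O)c3cc(OC)cc(OC)c3)c(OCc3ccc(OC)cc3)cc2o1 | intermediate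
9 | hydrazone of ketone 8 (C=N–NH2 in place of C=O) | COc1ccc(cc1)-c1cc2c(Br)c(C(=NN)c3cc(OC)cc(OC)c3)c(OCc3ccc(OC)cc3)cc2o1 | intermediate
10 | 4-bromo-5-[diazo(3,5-dimethoxyphenyl)methyl]-6-[(4-methoxybenzyl)oxy]-2-(4-methoxyphenyl)-1-benzofuran | COc1ccc(cc1)-c1cc2c(Br)c(C(=[N+]=[N-])c3cc(OC)cc(OC)c3)c(OCc3ccc(OC)cc3)cc2o1 | intermediate (not isolated)
11 | (2S,3R)-4-bromo-3-(3,5-dimethoxyphenyl)-2,6-bis(4-methoxyphenyl)-2,3-dihydrobenzo[1,2-b:5,4-b']difuran (2,3-cis) | COc1ccc([C@H]2Oc3cc4oc(-c5ccc(OC)cc5)cc4c(Br)c3[C@H]2c2cc(OC)cc(OC)c2)cc1 | intermediate (not isolated)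
12 | (2R,3R)-4-bromo-3-(3,5-dimethoxyphenyl)-2,6-bis(4-methoxyphenyl)-2,3-dihydrobenzo[1,2-b:5,4-b']difuran (2,3-trans) | COc1ccc([C@@H]2Oc3cc4oc(-c5ccc(OC)cc5)cc4c(Br)c3[C@H]2c2cc(OC)cc(OC)c2)cc1 | intermediate
13 | 1-chloro-3,5-dimethoxybenzene | COc1cc(Cl)cc(OC)c1 | starting material
14 | acetyl chloride | CC(Cl)=O | starting material
15 | 1-(2-chloro-4,6-dimethoxyphenyl)ethanone | CC(=O)c1c(Cl)cc(OC)cc1OC | intermediate
16 | 1-(2-chloro-4,6-dimethoxyphenyl)-2-[(2R,3R)-3-(3,5-dimethoxyphenyl)-2,6-bis(4-methoxyphenyl)-2,3-dihydrobenzo[1,2-b:5,4-b']difuran-4-yl]ethanone | COc1ccc([C@@H]2Oc3cc4oc(-c5ccc(OC)cc5)cc4c(CC(=O)c4c(Cl)cc(OC)cc4OC)c3[C@H]2c2cc(OC)cc(OC)c2)cc1 | intermediate (not isolated)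
17 | (2R,3R,5R,6R)-3-(3,5-dimethoxyphenyl)-2,6-bis(4-methoxyphenyl)-2,3,5,6-tetrahydrobenzodifuran in which C-4 (through CH2–C(=O)) and C-5 are joined to C-2 and C-1 of a 3,5-dimethoxybenzene ring (hexamethoxy seven-membered-ring ketone, both dihydrofurans trans) | COc1ccc([C@@H]2Oc3cc4c5c(c3[C@H]2c2cc(OC)cc(OC)c2)CC(=O)c2c(OC)cc(OC)cc2[C@H]5[C@H](c2ccc(OC)cc2)O4)cc1 | intermediate
18 | (2,4-dimethoxyphenyl)magnesium bromide | COc1ccc([Mg]Br)c(OC)c1 | starting material
19 | tertiary carbinol from 17: ring carbonyl replaced by C(OH)(2,4-dimethoxyphenyl), carbinol carbon of either configuration | COc1ccc([C@@H]2Oc3cc4c5c(c3[C@H]2c2cc(OC)cc(OC)c2)CC(O)(c2ccc(OC)cc2OC)c2c(OC)cc(OC)cc2[C@H]5[C@H](c2ccc(OC)cc2)O4)cc1 | intermediate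
20 | octa-O-methyl ether of the target (all five stereocentres R) | COc1ccc([C@@H]2Oc3cc4c5c(c3[C@H]2c2cc(OC)cc(OC)c2)C[C@H](c2ccc(OC)cc2OC)c2c(OC)cc(OC)cc2[C@H]5[C@H](c2ccc(OC)cc2)O4)cc1 | intermediate
21 | CNP0154047.1 | Oc1ccc([C@@H]2Oc3cc4c5c(c3[C@H]2c2cc(O)cc(O)c2)C[C@H](c2ccc(O)cc2O)c2c(O)cc(O)cc2[C@H]5[C@H](c2ccc(O)cc2)O4)cc1 | target

Total step count: 12. Longest linear sequence: 11 steps (steps 1 to 7 and 9 to 12).

Steps most likely to fail

Step 9 (labelled step). What may go wrong: premature oxidative addition at the C–Cl bond with self-arylation of the ketone, hydrodechlorination before ring closure, base-mediated rearomatisation of the alkylpalladium intermediate, or poor facial selectivity in the carbopalladation. The fallback uses known chemistry, sets out from 12 and 15 and comes back at 17; it uncouples the two bond formations and replaces the dearomatising event by arene C–H arylation followed by reduction. Ketone α-arylation alone (Pd(OAc)2, XPhos, K3PO4, toluene, 80 °C) would give the open-chain chloroaryl ketone 16, now isolated. Intramolecular direct C–H arylation at C-5 of the benzofuran (Pd(OAc)2, PCy3·HBF4, K2CO3, pivalic acid, DMA, 130 °C, concerted metalation–deprotonation) would close the seven-membered ring to the fully aromatic benzofuran-fused cycloheptanone F1. Cis-hydrogenation of the furan C-5=C-6 bond (H2 at 30 bar, Pd/C, EtOAc, 50 °C) should take place from the face opposite to the puckered CH2–C(=O) bridge, which itself sits anti to the C-3 aryl group, and would give the 5,6-cis-dihydrofuran ketone F2. Acid (BF3·OEt2, CH2Cl2) would then epimerise C-6 through the benzylic cation to the trans isomer 17.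

Step 7. What may go wrong: slow or incomplete carbene formation at the doubly ortho-substituted carbon, azine formation, low enantio-induction, or erosion at C-3 by elimination during the acid epimerisation. The fallback sets out from 8 and comes back at 12; it avoids the carbene by an ortho-quinone methide (4+1) annulation. Cleavage of the remaining 4-methoxybenzyl ether (CF3CO2H, anisole, CH2Cl2, 0 °C) would give the phenol ketone F3, and NaBH4 (MeOH, 0 °C) would give the o-hydroxybenzhydrol F4. Sodium p-toluenesulfinate with p-toluenesulfonic acid (CH2Cl2, rt) would exchange the benzylic hydroxyl for the sulfonyl group and give the sulfone F5. Cs2CO3 (CH2Cl2, rt) would eliminate sulfinate from F5 to the ortho-quinone methide F6, generated in the presence of the ylide of an enantiopure, isothiocineole-derived (4-methoxybenzyl)sulfonium triflate. Trans-selective (4+1) annulation would return 12.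

Step 11. What may go wrong: hydride delivery to the wrong face of the diarylmethyl cation, which would give the epimer at the aryl-bearing carbon of the seven-membered ring, or interception of the cation by the neighbouring 3,5-dimethoxyphenyl ring before reduction. The fallback sets out from 17 and comes back at 20; it reverses the order in which hydride and the aryl group reach this carbon, so that the arene and not the hydride enters from the open face of the cation, which should give the configuration opposite to that from the ionic hydrogenation. NaBH4 (MeOH/THF, 0 °C) would reduce 17 to the secondary benzylic alcohol F7, of either configuration at the carbinol carbon. Ionisation of F7 (BF3·OEt2, CH2Cl2, −40 °C) in the presence of 1,3-dimethoxybenzene (10 equiv) would give, by Friedel–Crafts alkylation at C-4 of that arene, the octamethyl ether 20.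

Further compounds
F1 | step 9 | benzofuran-fused cycloheptanone: (2R,3R)-dihydrobenzodifuran whose aromatic furan C-5 is bonded to C-1 of ring C, with CH2–C(=O) from C-4 to C-2 of ring C | COc1ccc([C@@H]2Oc3cc4oc(-c6ccc(OC)cc6)c5c4c(c3[C@H]2c2cc(OC)cc(OC)c2)CC(=O)c2c(OC)cc(OC)cc2-5)cc1
F2 | step 9 | (2R,3R,5R,6S)-isomer of 17 (5,6-cis-dihydrofuran) | COc1ccc([C@@H]2Oc3cc4c5c(c3[C@H]2c2cc(OC)cc(OC)c2)CC(=O)c2c(OC)cc(OC)cc2[C@H]5[C@@H](c2ccc(OC)cc2)O4)cc1
F3 | step 7 | [4-bromo-6-hydroxy-2-(4-methoxyphenyl)-1-benzofuran-5-yl](3,5-dimethoxyphenyl)methanone | COc1ccc(cc1)-c1cc2c(Br)c(C(=O)c3cc(OC)cc(OC)c3)c(O)cc2o1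
F4 | step 7 | 4-bromo-5-[hydroxy(3,5-dimethoxyphenyl)methyl]-2-(4-methoxyphenyl)-1-benzofuran-6-ol | COc1ccc(cc1)-c1cc2c(Br)c(C(O)c3cc(OC)cc(OC)c3)c(O)cc2o1
F5 | step 7 | 4-bromo-5-[(3,5-dimethoxyphenyl)(4-methylbenzenesulfonyl)methyl]-2-(4-methoxyphenyl)-1-benzofuran-6-ol (sulfone) | COc1ccc(cc1)-c1cc2c(Br)c(C(c3cc(OC)cc(OC)c3)S(=O)(=O)c3ccc(C)cc3)c(O)cc2o1
F6 | step 7 | 4-bromo-5-(3,5-dimethoxybenzylidene)-2-(4-methoxyphenyl)-1-benzofuran-6(5H)-one (ortho-quinone methide, not isolated) | COc1ccc(cc1)C1=CC2=C(Br)C(=Cc3cc(OC)cc(OC)c3)C(=O)C=C2O1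
F7 | step 11 | secondary alcohol from 17: ring carbonyl replaced by CH(OH), carbinol carbon of either configuration | COc1ccc([C@@H]2Oc3cc4c5c(c3[C@H]2c2cc(OC)cc(OC)c2)CC(O)c2c(OC)cc(OC)cc2[C@H]5[C@H](c2ccc(OC)cc2)O4)cc1
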